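**Plan**

- Numbering (germacrane type): C1 hemiketal carbon, C2–C3 its CH2CH2 link to C4 (methyl-bearing ether carbon), C5=C6 enol-lactone alkene, C7/C11/C12 butenolide carbons, C8 acyloxy carbon, C9, C10 (methyl-bearing), C13 acetoxymethyl carbon. Ring A = butenolide; ring B = oxolane C1–C2–C3–C4–O; ring C = nine-membered ring C4–C5=C6–C7–C8–C9–C10–C1–O.
- Retrosynthetic cuts, in order: C1–OH/C2–H (hydration of a C1=C2 enol ether), C11–C13 (Stille), C5=C6 (ring C), C1–O (ring B, alkyne hydroalkoxylation), C8–O ester, C7–C8 (Nozaki–Hiyama–Kishi), C2–C3 (acetylide + epoxide).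
- Forward: the C10–C1≡C2 fragment and the C3–C5 epoxide give the chain; ring A is attached intact at C7–C8; the side-chain ester follows; ring B is closed by gold catalysis; ring C is closed last by C5–C6 bond formation and elimination; C13 and the hemiketal are then unmasked.
- Enabling feature: C6 is the γ-carbon of butenolide ring A (a latent 2-silyloxyfuran nucleophile), C5 sits on quaternary C4 (a non-enolizable aldehyde), and C5=C6 is endocyclic in ring C. Ring closure by vinylogous aldol condensation can therefore give only the needed geometry (C4 cis to C7), the one disfavoured in open-chain ylidenebutenolides.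
- Stereochemistry: C10 from auxiliary-controlled allylation, C4 from (R)-2-methylglycidol, C8 from CBS reduction, C1 fixed by the oxygen bridge from C4 on hydration; the C5/C6 centres of the aldol adduct are erased.

Key step: step 16

Remark: 14 (C8 epimers) and 27 (C5/C6 epimers) are mixtures that converge in the following operation, so these centres are left undefined in their SMILES.

**Route**

Step 1
Reactants: 1 (S)-4-benzyl-3-propionyloxazolidin-2-one; 2 allyl iodide
Product: 4 (S)-4-benzyl-3-[(R)-2-methylpent-4-enoyl]oxazolidin-2-one, via sodium enolate 3 (not isolated)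
Conditions: NaN(SiMe3)2, THF, −78 °C; then 2, −78 to −40 °C
Reagents that add atoms: none
Why: The chelated sodium Z-enolate is shielded on one face by the benzyl group, so allyl iodide adds to the other face and sets the (R)-centre that becomes C10 (Evans asymmetric alkylation).

Step 2
Reactants: 4 (S)-4-benzyl-3-[(R)-2-methylpent-4-enoyl]oxazolidin-2-one
Product: 5 (R)-2-methylpent-4-en-1-ol
Conditions: LiBH4, H2O (1 equiv), Et2O, 0 °C
Reagents that add atoms: none
Why: Hydride attacks the exocyclic imide carbonyl and releases the auxiliary without touching the α-centre (reductive auxiliary cleavage).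

Step 3
Reactants: 5 (R)-2-methylpent-4-en-1-ol
Product: 6 (R)-2-methylpent-4-enal (used as a CH2Cl2 solution)
Conditions: Dess–Martin periodinane, CH2Cl2, 0 °C to rt
Reagents that add atoms: none
Why: Dess–Martin oxidation is non-basic and should give the α-branched aldehyde without epimerization.

Step 4
Reactants: 6 (R)-2-methylpent-4-enal
Product: 7 (R)-1,1-dibromo-3-methylhexa-1,5-diene
Conditions: CBr4, PPh3, Zn, CH2Cl2, 0 °C to rt
Reagents that add atoms: carbon tetrabromide, BrC(Br)(Br)Br
Why: The dibromomethylene ylide olefinates the aldehyde under neutral conditions (first stage of the Corey–Fuchs reaction), which adds the future C2 and keeps the α-centre intact.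

Step 5
Reactants: 8 (R)-2-methylglycidol
Product: 9 (S)-triethyl[(2-methyloxiran-2-yl)methoxy]silane
Conditions: TESCl, imidazole, CH2Cl2, 0 °C
Reagents that add atoms: chlorotriethylsilane, CC[Si](Cl)(CC)CC
Why: Silylation of the primary alcohol masks the future C5 oxygen as a triethylsilyl ether (the descriptor changes by CIP priority only).

Step 6
Reactants: 7 (R)-1,1-dibromo-3-methylhexa-1,5-diene; 9 (S)-triethyl[(2-methyloxiran-2-yl)methoxy]silane
Product: 11 (2S,6R)-2,6-dimethyl-1-(triethylsilyloxy)non-8-en-4-yn-2-ol, via lithium acetylide 10 (not isolated)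
Conditions: n-BuLi (2.1 equiv), THF, −78 to 0 °C; then −78 °C, BF3·OEt2, 9
Reagents that add atoms: none
Why: n-BuLi converts the dibromoalkene into the lithium acetylide (second stage of the Corey–Fuchs reaction), which opens the BF3-activated epoxide at its CH2 carbon by SN2 attack, so the quaternary C4 centre is carried over unchanged.

Step 7
Reactants: 11 (2S,6R)-2,6-dimethyl-1-(triethylsilyloxy)non-8-en-4-yn-2-ol
Product: 12 (3R,7S)-7-hydroxy-3,7-dimethyl-8-(triethylsilyloxy)oct-4-ynal
Conditions: O3, CH2Cl2/MeOH, −78 °C; then PPh3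
Reagents that add atoms: ozone, [O-][O+]=O
Why: Ozone reacts with the terminal alkene much faster than with the internal alkyne, and reductive work-up gives the C8 aldehyde (ozonolysis).

Step 8
Reactants: 12 (3R,7S)-7-hydroxy-3,7-dimethyl-8-(triethylsilyloxy)oct-4-ynal; 13 3,4-dibromofuran-2(5H)-one
Product: 14 3-bromo-4-[(3R,7S)-1,7-dihydroxy-3,7-dimethyl-8-(triethylsilyloxy)oct-4-yn-1-yl]furan-2(5H)-one (mixture of C8 epimers)
Conditions: CrCl2 (6 equiv), NiCl2 (2 mol %), 13 (2 equiv), DMF, rt
Reagents that add atoms: none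
Why: Zerovalent nickel should insert into the more electron-poor C4–Br bond at the β-carbon of the lactone, and the alkenylchromium formed by transmetalation adds to the aldehyde only (Nozaki–Hiyama–Kishi reaction), with the unselective C8 centre corrected in steps 9 and 10.

Step 9
Reactants: 14 3-bromo-4-[(3R,7S)-1,7-dihydroxy-3,7-dimethyl-8-(triethylsilyloxy)oct-4-yn-1-yl]furan-2(5H)-one
Product: 15 3-bromo-4-[(3R,7S)-7-hydroxy-3,7-dimethyl-8-(triethylsilyloxy)oct-4-ynoyl]furan-2(5H)-one
Conditions: Dess–Martin periodinane, CH2Cl2, 0 °C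
Reagents that add atoms: none
Why: Dess–Martin oxidation converts both C8 epimers into one ketone and leaves the tertiary alcohol untouched.

Step 10
Reactants: 15 3-bromo-4-[(3R,7S)-7-hydroxy-3,7-dimethyl-8-(triethylsilyloxy)oct-4-ynoyl]furan-2(5H)-one
Product: 16 3-bromo-4-[(1S,3R,7S)-1,7-dihydroxy-3,7-dimethyl-8-(triethylsilyloxy)oct-4-yn-1-yl]furan-2(5H)-one
Conditions: (R)-2-methyl-CBS-oxazaborolidine (0.3 equiv), catecholborane, toluene, −78 °C
Reagents that add atoms: none
Why: The (R)-oxazaborolidine–borane complex binds the ketone with the larger alkenyl (lactone) group away from the catalyst and delivers hydride to give the (S)-carbinol at C8 (Corey–Bakshi–Shibata reduction).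

Step 11
Reactants: 17 (tert-butyldimethylsilyloxy)acetaldehyde; 18 ethyl 2-(triphenylphosphoranylidene)propanoate
Product: 19 ethyl (E)-4-(tert-butyldimethylsilyloxy)-2-methylbut-2-enoate
Conditions: CH2Cl2, rt
Reagents that add atoms: none
Why: The stabilized ylide gives the (E)-trisubstituted enoate under thermodynamic control of oxaphosphetane formation (Wittig reaction).

Step 12
Reactants: 19 ethyl (E)-4-(tert-butyldimethylsilyloxy)-2-methylbut-2-enoate
Product: 20 (E)-4-(tert-butyldimethylsilyloxy)-2-methylbut-2-enoic acid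
Conditions: LiOH, THF/H2O, rt; then HCl (1 M) to pH 3 at 0 °C
Reagents that add atoms: lithium hydroxide, [Li+].[OH-]
Why: Saponification of the ethyl ester proceeds at the acyl carbon and leaves the primary silyl ether and the alkene geometry intact (ester hydrolysis).

Step 13
Reactants: 16 3-bromo-4-[(1S,3R,7S)-1,7-dihydroxy-3,7-dimethyl-8-(triethylsilyloxy)oct-4-yn-1-yl]furan-2(5H)-one; 20 (E)-4-(tert-butyldimethylsilyloxy)-2-methylbut-2-enoic acid
Product: 22 (1S,3R,7S)-1-(4-bromo-5-oxo-2,5-dihydrofuran-3-yl)-7-hydroxy-3,7-dimethyl-8-(triethylsilyloxy)oct-4-yn-1-yl (E)-4-(tert-butyldimethylsilyloxy)-2-methylbut-2-enoate, via mixed anhydride 21 (not isolated)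
Conditions: 2,4,6-trichlorobenzoyl chloride, Et3N, THF, rt; then 16, DMAP, toluene, rt
Reagents that add atoms: none
Why: DMAP opens the mixed anhydride at the less hindered aliphatic carbonyl and the acylpyridinium acylates the secondary C8 alcohol with retention, the tertiary C4 alcohol being too hindered to react (Yamaguchi esterification).

Step 14
Reactants: 22 (1S,3R,7S)-1-(4-bromo-5-oxo-2,5-dihydrofuran-3-yl)-7-hydroxy-3,7-dimethyl-8-(triethylsilyloxy)oct-4-yn-1-yl (E)-4-(tert-butyldimethylsilyloxy)-2-methylbut-2-enoate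
Product: 24 (1S,3R,7S)-1-(4-bromo-5-oxo-2,5-dihydrofuran-3-yl)-7-hydroxy-3,7-dimethyl-8-oxooct-4-yn-1-yl (E)-4-(tert-butyldimethylsilyloxy)-2-methylbut-2-enoate, via alkoxysulfonium chloride 23 (not isolated)
Conditions: (COCl)2, DMSO, CH2Cl2, −78 to −40 °C; then Et3N, −78 to 0 °C
Reagents that add atoms: none
Why: Chlorodimethylsulfonium chloride attacks the unhindered primary triethylsilyl ether oxygen with loss of TESCl and Et3N then converts the alkoxysulfonium salt into the C5 aldehyde (Swern oxidation of a primary TES ether), while the bulkier TBS ether and the tertiary alcohol should not react.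

Step 15
Reactants: 24 (1S,3R,7S)-1-(4-bromo-5-oxo-2,5-dihydrofuran-3-yl)-7-hydroxy-3,7-dimethyl-8-oxooct-4-yn-1-yl (E)-4-(tert-butyldimethylsilyloxy)-2-methylbut-2-enoate
Product: 25 (1S,3R)-1-(4-bromo-5-oxo-2,5-dihydrofuran-3-yl)-3-[(S)-5-formyl-5-methyl-4,5-dihydrofuran-2-yl]butyl (E)-4-(tert-butyldimethylsilyloxy)-2-methylbut-2-enoate
Conditions: (Ph3P)AuNTf2 (5 mol %), 4 Å molecular sieves, CH2Cl2, rt
Reagents that add atoms: none
Why: The cationic monovalent gold complex activates the alkyne, the C4 hydroxyl adds 5-endo-dig to C1 and protodeauration gives the 2,3-dihydrofuran (gold-catalysed alkyne hydroalkoxylation), which closes ring B as a planar C1=C2 enol ether without touching C4 or C10.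

Step 16
Reactants: 25 (1S,3R)-1-(4-bromo-5-oxo-2,5-dihydrofuran-3-yl)-3-[(S)-5-formyl-5-methyl-4,5-dihydrofuran-2-yl]butyl (E)-4-(tert-butyldimethylsilyloxy)-2-methylbut-2-enoate
Product: 28 11-bromo-13-nor-1,2-didehydro-1-deoxy derivative of the target carrying the side-chain hydroxyl as TBS ether (tricycle with C1=C2 enol ether and C5=C6 ylidene), via silyloxyfuran 26 (not isolated), via silyl aldol adduct 27 (not isolated)
Conditions: TBSOTf (3 equiv), iPr2NEt (6 equiv), CH2Cl2 (2 mM), 0 °C; then DBU (4 equiv), 0 °C to rt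
Reagents that add atoms: none
Why: Proposed new method: TBSOTf and iPr2NEt convert butenolide ring A into its 2-silyloxyfuran 26, whose C6 adds to the silyl-activated, non-enolizable C5 aldehyde in a vinylogous Mukaiyama aldol reaction (9-exo-trig closure of ring C, giving 27), and DBU then removes H6 and expels the C5 silyloxide by E1cB elimination to form the C5=C6 alkene. The closest known reaction type is the intermolecular one-pot silyl triflate/amine vinylogous aldol–elimination of 3-halo-4-substituted furan-2(5H)-ones with aldehydes to 5-ylidenebutenolides, which has not been used to close a nine-membered ring. Ring B holds C5 and C10 at its two α-positions and the flat furan fixes C6, C7 and C8, so few rotatable bonds have to be ordered in the transition state. No lasting stereocentre is formed, because the C5 and C6 centres of 27 are both erased and all diastereomers of 27 converge on 28. The C5=C6 geometry with C4 cis to C7, the less stable one in open-chain 4-substituted ylidenebutenolides, is the only one the nine-membered ring can hold. The step needs chemoselectivity for the aldehyde over the C1=C2 enol ether and ring closure over oligomerization, which excess amine (no protonation of the enol ether, hence no C1 oxocarbenium ion for a six-membered C6–C1 closure) and high dilution should secure.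

Step 17
Reactants: 28 11-bromo-13-nor-1,2-didehydro-1-deoxy derivative of the target carrying the side-chain hydroxyl as TBS ether
Product: 29 1,2-didehydro-1-deoxy-13-O-deacetyl derivative of the target carrying the side-chain hydroxyl as TBS ether
Conditions: Bu3SnCH2OH, Pd(PPh3)4 (10 mol %), 1,4-dioxane, 90 °C
Reagents that add atoms: (tributylstannyl)methanol, CCCC[Sn](CCCC)(CCCC)CO
Why: Zerovalent palladium inserts into the C11–Br bond of the α-bromo unsaturated lactone and the hydroxymethyl group is transferred from tin, which installs C13 (Stille coupling).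

Step 18
Reactants: 29 1,2-didehydro-1-deoxy-13-O-deacetyl derivative of the target carrying the side-chain hydroxyl as TBS ether
Product: 30 1,2-didehydro-1-deoxy derivative of the target carrying the side-chain hydroxyl as TBS ether
Conditions: Ac2O, pyridine, CH2Cl2, 0 °C
Reagents that add atoms: acetic anhydride, CC(=O)OC(C)=O
Why: The C13 hydroxyl is the only free hydroxyl and is acetylated under mild basic conditions that the enol ether tolerates (acylation).

Step 19
Reactants: 30 1,2-didehydro-1-deoxy derivative of the target carrying the side-chain hydroxyl as TBS ether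
Product: 31 target compound (CNP0154520.2)
Conditions: HF·pyridine, THF/H2O (10:1), 0 °C to rt
Reagents that add atoms: water, O
Why: HF·pyridine cleaves the primary allylic TBS ether and protonates the enol ether at C2, and water adds to the C1 oxocarbenium ion from the only open face, so the C1 hemiketal configuration is dictated by the oxygen bridge from C4 (desilylation and acid-catalysed enol ether hydration).

**Compound list**

1 | (S)-4-benzyl-3-propionyloxazolidin-2-one | CCC(=O)N1[C@@H](Cc2ccccc2)COC1=O | starting material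
2 | allyl iodide (3-iodoprop-1-ene) | C=CCI | starting material
3 | sodium (Z)-enolate of 1 | C/C=C(\[O-])N1[C@@H](Cc2ccccc2)COC1=O.[Na+] | intermediate
4 | (S)-4-benzyl-3-[(R)-2-methylpent-4-enoyl]oxazolidin-2-one | C=CC[C@@H](C)C(=O)N1[C@@H](Cc2ccccc2)COC1=O | intermediate
5 | (R)-2-methylpent-4-en-1-ol | C=CC[C@@H](C)CO | intermediate
6 | (R)-2-methylpent-4-enal | C=CC[C@@H](C)C=O | intermediate
7 | (R)-1,1-dibromo-3-methylhexa-1,5-diene | C=CC[C@@H](C)C=C(Br)Br | intermediate
8 | (R)-2-methylglycidol | C[C@@]1(CO)CO1 | starting material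
9 | (S)-triethyl[(2-methyloxiran-2-yl)methoxy]silane | C[C@@]1(CO[Si](CC)(CC)CC)CO1 | intermediate
10 | lithium (R)-3-methylhex-5-en-1-yn-1-ide | C=CC[C@@H](C)C#C[Li] | intermediate
11 | (2S,6R)-2,6-dimethyl-1-(triethylsilyloxy)non-8-en-4-yn-2-ol | C=CC[C@@H](C)C#CC[C@](C)(O)CO[Si](CC)(CC)CC | intermediate
12 | (3R,7S)-7-hydroxy-3,7-dimethyl-8-(triethylsilyloxy)oct-4-ynal | O=CC[C@@H](C)C#CC[C@](C)(O)CO[Si](CC)(CC)CC | intermediate
13 | 3,4-dibromofuran-2(5H)-one | O=C1OCC(Br)=C1Br | starting material
14 | 3-bromo-4-[(3R,7S)-1,7-dihydroxy-3,7-dimethyl-8-(triethylsilyloxy)oct-4-yn-1-yl]furan-2(5H)-one (C8 epimers) | O=C1OCC(C(O)C[C@@H](C)C#CC[C@](C)(O)CO[Si](CC)(CC)CC)=C1Br | intermediate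
15 | 3-bromo-4-[(3R,7S)-7-hydroxy-3,7-dimethyl-8-(triethylsilyloxy)oct-4-ynoyl]furan-2(5H)-one | O=C1OCC(C(=O)C[C@@H](C)C#CC[C@](C)(O)CO[Si](CC)(CC)CC)=C1Br | intermediate
16 | 3-bromo-4-[(1S,3R,7S)-1,7-dihydroxy-3,7-dimethyl-8-(triethylsilyloxy)oct-4-yn-1-yl]furan-2(5H)-one | O=C1OCC([C@@H](O)C[C@@H](C)C#CC[C@](C)(O)CO[Si](CC)(CC)CC)=C1Br | intermediate
17 | (tert-butyldimethylsilyloxy)acetaldehyde | CC(C)(C)[Si](C)(C)OCC=O | starting material
18 | ethyl 2-(triphenylphosphoranylidene)propanoate | CCOC(=O)C(C)=P(c1ccccc1)(c1ccccc1)c1ccccc1 | starting material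
19 | ethyl (E)-4-(tert-butyldimethylsilyloxy)-2-methylbut-2-enoate | CCOC(=O)/C(C)=C/CO[Si](C)(C)C(C)(C)C | intermediate
20 | (E)-4-(tert-butyldimethylsilyloxy)-2-methylbut-2-enoic acid | OC(=O)/C(C)=C/CO[Si](C)(C)C(C)(C)C | intermediate
21 | mixed anhydride of 20 with 2,4,6-trichlorobenzoic acid | O=C(OC(=O)c1c(Cl)cc(Cl)cc1Cl)/C(C)=C/CO[Si](C)(C)C(C)(C)C | intermediate
22 | (1S,3R,7S)-1-(4-bromo-5-oxo-2,5-dihydrofuran-3-yl)-7-hydroxy-3,7-dimethyl-8-(triethylsilyloxy)oct-4-yn-1-yl (E)-4-(tert-butyldimethylsilyloxy)-2-methylbut-2-enoate | O=C1OCC([C@@H](OC(=O)/C(C)=C/CO[Si](C)(C)C(C)(C)C)C[C@@H](C)C#CC[C@](C)(O)CO[Si](CC)(CC)CC)=C1Br | intermediate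
23 | alkoxydimethylsulfonium chloride of 22 (Me2S+ on the C5 oxygen in place of SiEt3) | O=C1OCC([C@@H](OC(=O)/C(C)=C/CO[Si](C)(C)C(C)(C)C)C[C@@H](C)C#CC[C@](C)(O)CO[S+](C)C)=C1Br.[Cl-] | intermediate
24 | (1S,3R,7S)-1-(4-bromo-5-oxo-2,5-dihydrofuran-3-yl)-7-hydroxy-3,7-dimethyl-8-oxooct-4-yn-1-yl (E)-4-(tert-butyldimethylsilyloxy)-2-methylbut-2-enoate | O=C1OCC([C@@H](OC(=O)/C(C)=C/CO[Si](C)(C)C(C)(C)C)C[C@@H](C)C#CC[C@](C)(O)C=O)=C1Br | intermediate
25 | (1S,3R)-1-(4-bromo-5-oxo-2,5-dihydrofuran-3-yl)-3-[(S)-5-formyl-5-methyl-4,5-dihydrofuran-2-yl]butyl (E)-4-(tert-butyldimethylsilyloxy)-2-methylbut-2-enoate | O=C[C@]1(C)CC=C(O1)[C@H](C)C[C@H](OC(=O)/C(C)=C/CO[Si](C)(C)C(C)(C)C)C2=C(Br)C(=O)OC2 | intermediate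
26 | 2-(tert-butyldimethylsilyloxy)furan form of 25 (3-bromo-2-silyloxyfuran-4-yl in place of the butenolide) | O=C[C@]1(C)CC=C(O1)[C@H](C)C[C@H](OC(=O)/C(C)=C/CO[Si](C)(C)C(C)(C)C)c2coc(O[Si](C)(C)C(C)(C)C)c2Br | intermediate
27 | nine-membered-ring silyl aldol adduct (C5–OTBS and C6–H; mixture of C5 and C6 epimers) | O=C1OC2C(O[Si](C)(C)C(C)(C)C)[C@]3(C)CC=C(O3)[C@H](C)C[C@H](OC(=O)/C(C)=C/CO[Si](C)(C)C(C)(C)C)C2=C1Br | intermediate
28 | 11-bromo-13-nor-1,2-didehydro-1-deoxy derivative of the target carrying the side-chain hydroxyl as TBS ether | O=C1O/C2=C/[C@]3(C)CC=C(O3)[C@H](C)C[C@H](OC(=O)/C(C)=C/CO[Si](C)(C)C(C)(C)C)C2=C1Br | intermediate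
29 | 1,2-didehydro-1-deoxy-13-O-deacetyl derivative of the target carrying the side-chain hydroxyl as TBS ether | O=C1O/C2=C/[C@]3(C)CC=C(O3)[C@H](C)C[C@H](OC(=O)/C(C)=C/CO[Si](C)(C)C(C)(C)C)C2=C1CO | intermediate
30 | 1,2-didehydro-1-deoxy derivative of the target carrying the side-chain hydroxyl as TBS ether | O=C1O/C2=C/[C@]3(C)CC=C(O3)[C@H](C)C[C@H](OC(=O)/C(C)=C/CO[Si](C)(C)C(C)(C)C)C2=C1COC(C)=O | intermediate
31 | target compound CNP0154520.2 | CC(=O)OCC1=C2/C(=C\[C@]3(C)CC[C@@](O)(O3)[C@H](C)C[C@@H]2OC(=O)/C(C)=C/CO)OC1=O | target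

**Totals**

Total step count: 19. Longest linear sequence: 16 steps (steps 1–4, 6–10 and 13–19).

**Steps most likely to fail**

Step 16 (proposed new method). The strained nine-membered transition state may lose to intermolecular aldol addition and oligomerization, or adventitious acid may protonate the enol ether and divert the silyloxyfuran into a six-membered C6–C1 closure. The fallback uses known reaction types, sets out from 22 and comes back at 28. Compound 22 is converted through its 2-(trimethylsilyloxy)furan (TMSOTf, Et3N, CH2Cl2, 0 °C) and NBS at −78 °C, with mild acidic work-up to free the tertiary alcohol, into the γ-bromobutenolide F1. A Michaelis–Arbuzov reaction with P(OMe)3 in toluene at 80 °C gives the dimethyl phosphonate F2. The conditions of step 14 give the phosphonate hydroxy aldehyde F3, and the conditions of step 15 give the phosphonate dihydrofuran aldehyde F4. LiCl and DBU in MeCN at 2 mM should then close ring C by intramolecular Horner–Wadsworth–Emmons olefination, an established ring-closing reaction that lactone γ-phosphonates undergo with aldehydes, to give 28. This replaces the reversible Lewis-acid aldol by an irreversible olefination under base only.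

Step 8. Nickel may insert unselectively into the two C–Br bonds, the acidic γ-CH2 of the lactone may protonate the alkenylchromium species, and the lactone may migrate to the newly formed C8 alkoxide. The fallback sets out from 12 and 13 and comes back at 15, so that step 9 is not needed and no free C8 alcohol is formed before the ketone. Pinnick oxidation of 12 (NaClO2, NaH2PO4, 2-methyl-2-butene, t-BuOH/H2O) gives the carboxylic acid F5. PhSH, DCC and DMAP (5 mol %) give the S-phenyl thioester F6. Separately, 13 is stannylated at the more reactive C4 position (Bu3SnSnBu3, Pd(PPh3)4, toluene) to give the alkenylstannane F7. Liebeskind–Srogl coupling of F6 with F7 (Pd2(dba)3, tri(2-furyl)phosphine, copper thiophene-2-carboxylate Cu(O2CC4H3S), THF, rt) should give ketone 15 directly.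

Step 15. The C4 hydroxyl, deactivated by the neighbouring formyl group, may add too slowly to the gold-activated alkyne, and the α-hydroxy aldehyde may decay by hydration or oligomerization. The fallback changes the order of events, sets out from 22 and comes back at 25. Gold catalysis under the conditions of step 15 is applied to 22 itself and should give the dihydrofuran triethylsilyl ether F8. HF·pyridine buffered with excess pyridine in THF at 0 °C should remove the primary TES group selectively and give the dihydrofuran primary alcohol F9. Parikh–Doering oxidation (SO3·pyridine, DMSO, iPr2NEt, 0 °C), which is compatible with the enol ether, then gives 25.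

**Further compounds**

F1 | step 16 | (1S,3R,7S)-1-(2,4-dibromo-5-oxo-2,5-dihydrofuran-3-yl)-7-hydroxy-3,7-dimethyl-8-(triethylsilyloxy)oct-4-yn-1-yl (E)-4-(tert-butyldimethylsilyloxy)-2-methylbut-2-enoate (C6 epimers) | O=C1OC(Br)C([C@@H](OC(=O)/C(C)=C/CO[Si](C)(C)C(C)(C)C)C[C@@H](C)C#CC[C@](C)(O)CO[Si](CC)(CC)CC)=C1Br
F2 | step 16 | dimethyl phosphonate of F1 (P(O)(OMe)2 on C6 in place of Br; C6 epimers) | O=C1OC(P(=O)(OC)OC)C([C@@H](OC(=O)/C(C)=C/CO[Si](C)(C)C(C)(C)C)C[C@@H](C)C#CC[C@](C)(O)CO[Si](CC)(CC)CC)=C1Br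
F3 | step 16 | C5 aldehyde of F2 (CHO in place of CH2OSiEt3) | O=C1OC(P(=O)(OC)OC)C([C@@H](OC(=O)/C(C)=C/CO[Si](C)(C)C(C)(C)C)C[C@@H](C)C#CC[C@](C)(O)C=O)=C1Br
F4 | step 16 | C6 dimethyl phosphonate of 25 | O=C[C@]1(C)CC=C(O1)[C@H](C)C[C@H](OC(=O)/C(C)=C/CO[Si](C)(C)C(C)(C)C)C2=C(Br)C(=O)OC2P(=O)(OC)OC
F5 | step 8 | (3R,7S)-7-hydroxy-3,7-dimethyl-8-(triethylsilyloxy)oct-4-ynoic acid | OC(=O)C[C@@H](C)C#CC[C@](C)(O)CO[Si](CC)(CC)CC
F6 | step 8 | S-phenyl (3R,7S)-7-hydroxy-3,7-dimethyl-8-(triethylsilyloxy)oct-4-ynethioate | O=C(Sc1ccccc1)C[C@@H](C)C#CC[C@](C)(O)CO[Si](CC)(CC)CC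
F7 | step 8 | 3-bromo-4-(tributylstannyl)furan-2(5H)-one | O=C1OCC([Sn](CCCC)(CCCC)CCCC)=C1Br
F8 | step 15 | (1S,3R)-1-(4-bromo-5-oxo-2,5-dihydrofuran-3-yl)-3-[(S)-5-methyl-5-(triethylsilyloxymethyl)-4,5-dihydrofuran-2-yl]butyl (E)-4-(tert-butyldimethylsilyloxy)-2-methylbut-2-enoate | CC[Si](CC)(CC)OC[C@]1(C)CC=C(O1)[C@H](C)C[C@H](OC(=O)/C(C)=C/CO[Si](C)(C)C(C)(C)C)C2=C(Br)C(=O)OC2
F9 | step 15 | (1S,3R)-1-(4-bromo-5-oxo-2,5-dihydrofuran-3-yl)-3-[(S)-5-(hydroxymethyl)-5-methyl-4,5-dihydrofuran-2-yl]butyl (E)-4-(tert-butyldimethylsilyloxy)-2-methylbut-2-enoate | OC[C@]1(C)CC=C(O1)[C@H](C)C[C@H](OC(=O)/C(C)=C/CO[Si](C)(C)C(C)(C)C)C2=C(Br)C(=O)OC2
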